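The route disconnects the (E)-nonenyl chain from C10, the carbon of the dihydropyran ring that lies between the ring oxygen O11 and the C21=C22 alkene. This position is the terminus of an allyl oxocarbenium ion, so the key step is a stereoconvergent Ferrier-type alkenylation. A transposed glycal (enol ether C10=C22, carbinol at C21, both epimers) is ionised and captured by potassium (E)-non-1-enyltrifluoroborate, forming the C9–C10 bond, the C21=C22 alkene and the C10 stereocentre at once. The tetracyclic precursor comes from a cyclopentanone by acetoacetate-dianion spirolactonisation, an intramolecular aldol onto a vicinal tricarbonyl and a pyranone annulation.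

Key step: step 8

Remark (numbering used in the text): C1–C9 nonenyl chain (C8=C9); C10 pyran CH bearing it; O11 pyran oxygen; C12 quaternary carbon bearing O11; C13 lactone carbonyl; O14 lactone ring oxygen; C15 carbon bearing O14; C16, C17, C18 cyclopentane CH2, CH(OH), CH2; C19 ring-fusion CH; C20 CH between C19 and C12; C21=C22 pyran alkene (C22 bears CH3); C23, C24 the CH2 and CHOH of the third bridge.
Assumption: 2-(bromomethyl)but-1-ene (2) is taken as a catalogue reagent.

Step 1
Reactants: 1 (S)-4-(tert-butyldimethylsilyloxy)cyclopent-2-en-1-one; 2 2-(bromomethyl)but-1-ene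
Product: 5 (2R,4R)-4-(tert-butyldimethylsilyloxy)-2-(2-methylidenebutyl)cyclopentan-1-one, via silyl enol ether 3 (not isolated), via lithium enolate 4 (not isolated)
Conditions: PhMe2SiH, [(Ph3P)CuH]6 (cat.), toluene, rt; MeLi, THF, 0 °C; then 2, DMPU, −78 to −30 °C
Reagents that add atoms: 2-(bromomethyl)but-1-ene, CCC(=C)CBr
Why: CuH-catalysed 1,4-hydrosilylation should give the regiodefined enol ether C15=C19, MeLi unveils the lithium enolate, and its alkylation by the allylic bromide should occur anti to the C17 silyloxy group, setting C19 trans to OTBS (enolate alkylation).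

Step 2
Reactants: 5; 6 methyl acetoacetate
Product: 8 spiro β-keto δ-lactone (O14 cis to the C19 arm), via aldol adduct 7 (not isolated)
Conditions: 6, NaH then n-BuLi, THF, 0 °C; 5, −78 °C; then 0.1 M aq NaOH, THF, rt; 1 M HCl
Reagents that add atoms: methyl acetoacetate, COC(=O)CC(C)=O
Why: The γ-carbon of the Weiler dianion should add to the ketone anti to the adjacent C19 arm, which sets C15 with O14 cis to that arm and C23 cis to OTBS, and the tertiary alkoxide then closes the δ-lactone on the methyl ester (aldol addition and lactonisation).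

Step 3
Reactants: 8; 9 N,N-dimethylformamide dimethyl acetal
Product: 10 C12-(dimethylaminomethylidene) derivative of 8
Conditions: 9, CH2Cl2, rt
Reagents that add atoms: N,N-dimethylformamide dimethyl acetal, COC(OC)N(C)C
Why: The amide acetal should condense at the doubly activated C12 methylene of the cyclic β-keto lactone (enaminone formation), the only acidic CH2 in the molecule.

Step 4
Reactants: 10; 11 ozone
Product: 13 tricyclic hydroxy diketo lactone (C20 epimers), via vicinal tricarbonyl 12 (not isolated)
Conditions: O3, CH2Cl2, −78 °C; Me2S, −78 °C to rt; then Et3N (cat.), 4 Å MS, rt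
Reagents that add atoms: ozone, [O-][O+]=O
Why: Ozonolysis should cleave the enaminone to the vicinal tricarbonyl (Wasserman type) and the 1,1-disubstituted alkene to the ethyl ketone, whose C20 enol then adds to the central carbonyl C12 in a six-membered intramolecular aldol; because O14 and the C20 arm are cis on the cyclopentane, the 2-oxabicyclo[2.2.2]octane can only form with the cyclopentane on the lactone side, which fixes C12, while C20 is left uncontrolled.

Step 5
Reactants: 13; 14 tert-butoxybis(dimethylamino)methane
Product: 16 tetracyclic 2,3-dihydro-4H-pyran-4-one (C20 epimers), via enaminone 15 (not isolated)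
Conditions: 14, toluene, 60 °C; then TsOH·H2O, CH2Cl2, rt
Reagents that add atoms: tert-butoxybis(dimethylamino)methane, CC(C)(C)OC(N(C)C)N(C)C
Why: Aminomethylenation should take place at the unhindered ethyl CH2 (C22) in preference to the neopentyl bridge CH2 (C23), and acid-catalysed addition–elimination by the tertiary C12 hydroxyl then closes the dihydropyranone (β-hydroxy ketone to dihydropyranone annulation).

Step 6
Reactants: 16
Product: 19 transposed glycal diol (C21 epimers), via dilithium bis-enolate 17 (not isolated), via cis-pyranone 18 (not isolated)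
Conditions: LDA (3 equiv), THF, −78 °C; 2,6-di-tert-butyl-4-methylphenol, −78 °C; then CeCl3·7H2O, NaBH4, MeOH, −78 °C; aq NH4Cl
Reagents that add atoms: none
Why: Both C20 epimers give the same planar pyran-4-olate, which the bulky phenol should protonate at C20 from the face anti to C18 (Zimmerman-type kinetic protonation, H20 cis to H19), and immediate Luche reduction prevents re-equilibration, delivers hydride to the C24 ketone from the open face next to the lactone bridge (OH towards the C19–C20 bridge) and reduces the vinylogous ester 1,2 to the allylic alcohol.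

Step 7
Reactants: 20 non-1-yne; 21 pinacolborane; 22 potassium hydrogen difluoride
Product: 24 potassium (E)-non-1-enyltrifluoroborate, via pinacol boronate 23 (not isolated)
Conditions: 21, Cp2ZrHCl (cat.), Et3N (cat.), 60 °C; then aq KHF2, MeOH, rt
Reagents that add atoms: pinacolborane, CC1(C)OBOC1(C)C; potassium hydrogen difluoride, [K+].[F-].F
Why: Zirconium-catalysed syn-hydroboration of the terminal alkyne should give the (E)-alkenylboronate, which KHF2 converts into the trifluoroborate.

Step 8
Reactants: 19; 24
Product: 26 17-O-TBS ether of the target, via allyl oxocarbenium ion 25 (not isolated)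
Conditions: 24 (2.5 equiv), BF3·OEt2 (3 equiv), CH2Cl2/MeCN, −40 to 0 °C
Reagents that add atoms: potassium (E)-non-1-enyltrifluoroborate, CCCCCCC/C=C/[B-](F)(F)F.[K+]
Why: BF3·OEt2 should ionise the vinylogous hemiacetal hydroxyl at C21 of either epimer to the same allyl oxocarbenium ion O11=C10–C22=C21, and the alkenyldifluoroborane formed in situ from 24 transfers its nonenyl group to C10 with retention of the (E)-geometry and shift of the ring alkene to C21=C22. The closest known reaction type is the Ferrier (type I) C-glycosylation of glycals, run here as a BF3-mediated addition of a potassium alkenyltrifluoroborate to a cyclic oxocarbenium ion. No ring is closed. The new stereocentre C10 is under substrate control: the C12–C20 bond is locked in the bicycle, so the cation is a fixed sofa with C20 as the flap, and chair-like pseudoaxial attack anti to that flap places the nonenyl group cis to the lactone carbonyl carbon C13 and free of A(1,2) strain with the C22 methyl group. The step needs regioselectivity for C10 over C21, secured by attack at the oxygen-stabilised terminus as in Ferrier reactions, and facial selectivity, secured by the locked ring; the free C24 hydroxyl cannot reach C10 and the silyl ether should survive the low temperature.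

Step 9
Reactants: 26
Product: 27 CNP0127096.1 (target)
Conditions: HF·pyridine, pyridine, THF, 0 °C to rt
Reagents that add atoms: none
Why: Buffered fluoride cleavage of the secondary TBS ether should leave the doubly allylic ether at C10 and the hindered bridged lactone untouched (silyl ether deprotection).

Compound list
1 | (S)-4-(tert-butyldimethylsilyloxy)cyclopent-2-en-1-one | O=C1C[C@H](O[Si](C)(C)C(C)(C)C)C=C1 | starting material
2 | 2-(bromomethyl)but-1-ene | CCC(=C)CBr | starting material
3 | dimethyl(phenyl)silyl enol ether of the reduced enone (enol C15=C19, remote from the silyloxy carbon) | C[Si](C)(OC1=CC[C@@H](O[Si](C)(C)C(C)(C)C)C1)c1ccccc1 | intermediate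
4 | lithium enolate corresponding to 3 | [Li+].[O-]C1=CC[C@@H](O[Si](C)(C)C(C)(C)C)C1 | intermediate
5 | (2R,4R)-4-(tert-butyldimethylsilyloxy)-2-(2-methylidenebutyl)cyclopentan-1-one (2,4-trans) | O=C1C[C@H](O[Si](C)(C)C(C)(C)C)C[C@H]1CC(=C)CC | intermediate
6 | methyl acetoacetate | COC(=O)CC(C)=O | starting material
7 | methyl 4-[1-hydroxy-2-(2-methylidenebutyl)-4-(silyloxy)cyclopentyl]-3-oxobutanoate (OH cis to the arm, trans to OTBS) | COC(=O)CC(=O)C[C@]1(O)C[C@H](O[Si](C)(C)C(C)(C)C)C[C@H]1CC(=C)CC | intermediate
8 | 3-(tert-butyldimethylsilyloxy)-1-(2-methylidenebutyl)-6-oxaspiro[4.5]decane-7,9-dione (ring O cis to the C1 arm, trans to OTBS; enolisable) | O=C1CC(=O)C[C@]2(O1)C[C@H](O[Si](C)(C)C(C)(C)C)C[C@H]2CC(=C)CC | intermediate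
9 | N,N-dimethylformamide dimethyl acetal | COC(OC)N(C)C | starting material
10 | 8-(dimethylaminomethylidene) derivative of 8 | O=C1C(=CN(C)C)C(=O)C[C@]2(O1)C[C@H](O[Si](C)(C)C(C)(C)C)C[C@H]2CC(=C)CC | intermediate
11 | ozone | [O-][O+]=O | starting material
12 | 3-(tert-butyldimethylsilyloxy)-1-(2-oxobutyl)-6-oxaspiro[4.5]decane-7,8,9-trione | O=C1C(=O)C(=O)C[C@]2(O1)C[C@H](O[Si](C)(C)C(C)(C)C)C[C@H]2CC(=O)CC | intermediate
13 | 2-oxabicyclo[2.2.2]octan-3-one with OH on C12, ketone at C24, propanoyl on C20 and the silyloxy-cyclopentane fused at C15–C19 on the lactone side (C20 epimers) | O[C@@]12C(=O)O[C@]3(C[C@H](O[Si](C)(C)C(C)(C)C)C[C@H]3C1C(=O)CC)CC2=O | intermediate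
14 | tert-butoxybis(dimethylamino)methane (Bredereck's reagent) | CC(C)(C)OC(N(C)C)N(C)C | starting material
15 | enaminone of 13 (C22=CH–NMe2) | O[C@@]12C(=O)O[C@]3(C[C@H](O[Si](C)(C)C(C)(C)C)C[C@H]3C1C(=O)C(C)=CN(C)C)CC2=O | intermediate
16 | tetracyclic dihydropyranone O11–C10H=C22(CH3)–C21(=O)–C20 with C24 ketone (C20 epimers) | C1O[C@@]23C(=O)O[C@]4(C[C@H](O[Si](C)(C)C(C)(C)C)C[C@H]4C2C(=O)C=1C)CC3=O | intermediate
17 | dilithium bis-enolate of 16 (pyran-4-olate C20=C21–O⁻ and enolate C23=C24–O⁻) | [Li+].[Li+].C1O[C@@]23C(=O)O[C@]4(C[C@H](O[Si](C)(C)C(C)(C)C)C[C@H]4C2=C([O-])C=1C)C=C3[O-] | intermediate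
18 | dihydropyranone with H20 cis to H19 (pyranone on the lactone side) | C1O[C@@]23C(=O)O[C@]4(C[C@H](O[Si](C)(C)C(C)(C)C)C[C@H]4[C@H]2C(=O)C=1C)CC3=O | intermediate
19 | transposed glycal: enol ether C10=C22, carbinol at C21 (both epimers), C24 alcohol with OH towards the C19–C20 bridge | C1O[C@@]23C(=O)O[C@]4(C[C@H](O[Si](C)(C)C(C)(C)C)C[C@H]4[C@H]2C(O)C=1C)C[C@H]3O | intermediate
20 | non-1-yne | CCCCCCCC#C | starting material
21 | pinacolborane | CC1(C)OBOC1(C)C | starting material
22 | potassium hydrogen difluoride | [K+].[F-].F | starting material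
23 | (E)-non-1-enylboronic acid pinacol ester | CCCCCCC/C=C/B1OC(C)(C)C(C)(C)O1 | intermediate
24 | potassium (E)-non-1-enyltrifluoroborate | CCCCCCC/C=C/[B-](F)(F)F.[K+] | intermediate
25 | allyl oxocarbenium ion O11=C10–C22=C21 | C1=[O+][C@@]23C(=O)O[C@]4(C[C@H](O[Si](C)(C)C(C)(C)C)C[C@H]4[C@H]2C=C1C)C[C@H]3O | intermediate
26 | 17-O-tert-butyldimethylsilyl ether of the target | CCCCCCC/C=C/[C@H]1O[C@@]23C(=O)O[C@]4(C[C@H](O[Si](C)(C)C(C)(C)C)C[C@H]4[C@H]2C=C1C)C[C@H]3O | intermediate
27 | CNP0127096.1 (C10 R, C12 S, C15 R, C17 R, C19 S, C20 R, C24 R) | CCCCCCC/C=C/[C@H]1O[C@@]23C(=O)O[C@]4(C[C@H](O)C[C@H]4[C@H]2C=C1C)C[C@H]3O | target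

Total step count: 9. Longest linear sequence: 8 (steps 1–6, 8, 9).

Steps most likely to fail

Step 6. The proton may be delivered to C20 with poor facial selectivity, or the kinetic ketone may re-equilibrate to the trans isomer before it is reduced.

Step 5. The formamide acetal may condense at the bridge methylene C23 next to the C24 ketone, and 13 may undergo retro-aldol cleavage or α-ketol shift on basic heating. The fallback delivers the formyl carbon through a tether. It sets out from 13: acetic formic anhydride/pyridine gives the C12 formate F1, and LiHMDS at −78 °C should make the C22 enolate attack the formate carbonyl (intramolecular Claisen-type acylation) to give the cyclic lactol F2. TsOH-mediated dehydration comes back at 16.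

Step 8. The nucleophile may attack the exposed convex face instead of the pseudoaxial trajectory, or attack C21.

Further compounds
F1 | step 5 | C12 formate of 13 | O=CO[C@@]12C(=O)O[C@]3(C[C@H](O[Si](C)(C)C(C)(C)C)C[C@H]3C1C(=O)CC)CC2=O
F2 | step 5 | 2-hydroxytetrahydropyran-4-one lactol (C10 hemiacetal) | OC1O[C@@]23C(=O)O[C@]4(C[C@H](O[Si](C)(C)C(C)(C)C)C[C@H]4C2C(=O)C1C)CC3=O
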